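**Retrosynthetic overview**
1. Numbering (germacranolide): C10 (C14H3, O5)–C1–C2–C3 (OAc)–C4 (C15H2OH)–C5 (O5)–C6 (lactone O)–C7–C8 (ester)–C9; C11–C13 = methylene lactone. Ring B = oxepane O5–C5–C6–C7–C8–C9–C10, ring A = oxepane O5–C5–C4–C3–C2–C1–C10 (together an 11-oxabicyclo[4.4.1]undecane).
2. Enabling feature: C10 is a fully substituted ether carbon (O5, C14, C1, C9) and C9H2 lies between it and the C8 carbinol. With C8 as a ketone, C9 is enolisable and C10 can be the oxygen-bearing terminus of a C10–C1–C2 allyl unit, so C9–C10 closes ring B and leaves C1 as a vinyl handle for ring A.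
3. Disconnections: side-chain esters and methylene unmasking; ring A by RCM at C1=C2, then hydrogenation; ring B by palladium-catalysed cycloisomerisation of a β-keto ester onto an O5-(1-methylallenyl) ether.
4. The open-chain precursor comes from (R)-3-hydroxy-γ-butyrolactone (C15, C4, C5, C6) by two auxiliary-controlled syn aldols: with acrolein (C3, C4) and with a succinate imide (C6, C7, lactonising).
5. Ring order: γ-lactone (step 12), ring B (step 16), ring A (step 17); the α-methylene lactone travels as its dimethylamine adduct from step 14 to step 27.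

Key step: step 16

Remark: as written, the target has C4 (on C5) and C1 (on C10) on opposite faces of ring B, trans across O5 (an inside–outside oxabicycle), so C10 cannot be set by a bridging closure; it is set at the monocyclic stage (step 16) and ring A is closed afterwards.

**Route**

Step 1
Reactants: 1 (R)-3-hydroxy-γ-butyrolactone; 2 propargyl bromide
Product: 3 (4R)-4-(prop-2-yn-1-yloxy)oxolan-2-one
Conditions: Ag2O, 4 Å MS, CH2Cl2, dark, rt
Reagents that add atoms: none
Why: Silver-oxide-mediated Williamson etherification alkylates the hydroxyl without a free alkoxide, which avoids β-elimination of the β-hydroxy lactone to the butenolide; the stereocentre (future C5) is untouched.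

Step 2
Reactants: 3 (4R)-4-(prop-2-yn-1-yloxy)oxolan-2-one
Product: 6 (3R)-4-(tert-butyldimethylsilyloxy)-3-(prop-2-yn-1-yloxy)butanoic acid, via potassium hydroxy carboxylate 4 (not isolated), via silyl ester silyl ether 5 (not isolated)
Conditions: KOH, MeOH/H2O, 0 °C, evaporate; TBSCl, imidazole, DMF, rt; K2CO3 (cat.), MeOH/H2O, 0 °C; pH 5
Reagents that add atoms: potassium hydroxide, [K+].[OH-]; tert-butyldimethylsilyl chloride, CC(C)(C)[Si](C)(C)Cl
Why: Saponification opens the lactone, exhaustive silylation caps carboxylate and primary hydroxyl (future O6), and the labile silyl ester is then hydrolysed selectively, a standard conversion of a γ-lactone into a γ-silyloxy acid.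

Step 3
Reactants: 6 (3R)-4-(tert-butyldimethylsilyloxy)-3-(prop-2-yn-1-yloxy)butanoic acid; 7 (R)-4-benzyl-2-oxazolidinone
Product: 9 (4R)-4-benzyl-3-[(3R)-4-(tert-butyldimethylsilyloxy)-3-(prop-2-yn-1-yloxy)butanoyl]oxazolidin-2-one, via mixed pivalic anhydride 8 (not isolated)
Conditions: PivCl, Et3N, THF, −20 °C; LiCl, 7, rt
Reagents that add atoms: none
Why: Mixed-anhydride N-acylation of the oxazolidinone (LiCl/Et3N variant) installs the Evans auxiliary on C15 without eliminating the β-alkoxy group.

Step 4
Reactants: 9 imide; 10 acrolein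
Product: 11 (4R)-4-benzyl-3-{(2S,3S)-3-hydroxy-2-[(1R)-2-(tert-butyldimethylsilyloxy)-1-(prop-2-yn-1-yloxy)ethyl]pent-4-enoyl}oxazolidin-2-one
Conditions: Bu2BOTf, iPr2NEt, CH2Cl2, 0 °C; 10, −78 → 0 °C; pH 7 buffer, MeOH, H2O2
Reagents that add atoms: none
Why: Evans syn aldol: the Z-boron enolate adds to acrolein through a Zimmerman–Traxler chair on the face dictated by the (R)-auxiliary, setting C4 and C3 (2,3-syn) and delivering the C3 vinyl carbinol directly, with C5 as a spectator.

Step 5
Reactants: 11 syn-aldol imide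
Product: 12 (2S,3S)-2-[(1R)-2-(tert-butyldimethylsilyloxy)-1-(prop-2-yn-1-yloxy)ethyl]pent-4-ene-1,3-diol
Conditions: LiBH4, MeOH (1 equiv), THF, 0 °C
Reagents that add atoms: none
Why: Reductive cleavage of the imide with LiBH4 gives the C15 primary alcohol and returns the auxiliary without epimerising C4.

Step 6
Reactants: 12 diol
Product: 13 O3,O15-dibenzyl ether of 12
Conditions: NaH, BnBr, Bu4NI (cat.), THF/DMF, 0 °C → rt
Reagents that add atoms: benzyl bromide, BrCc1ccccc1
Why: Double Williamson benzylation protects O3 and O15 as ethers that survive the basic allene steps and palladium and leave together in step 18.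

Step 7
Reactants: 13 propargyl ether
Product: 14 O5-allenyl (propa-1,2-dienyl) ether
Conditions: KOtBu (0.3 equiv), THF, rt
Reagents that add atoms: none
Why: Base-catalysed propargyl–allenyl isomerisation gives the oxygen-conjugated alkoxyallene.

Step 8
Reactants: 14 allenyl ether
Product: 16 O5-(buta-2,3-dien-2-yl) ether (1-methylallenyl ether), via lithioallene 15 (not isolated)
Conditions: n-BuLi, THF, −78 °C; MeI, −78 → 0 °C
Reagents that add atoms: iodomethane, CI
Why: Alkoxyallenes are lithiated at the oxygen-bearing sp2 carbon at −78 °C and C-methylation with MeI installs C14 on C10, the low temperature keeping the benzyl allyl ether from Wittig rearrangement.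

Step 9
Reactants: 16 silyl ether
Product: 17 primary alcohol (C6–OH)
Conditions: Bu4NF, THF, 0 °C
Reagents that add atoms: none
Why: Fluoride cleaves the only silyl ether under basic conditions that leave the acid-sensitive allenyl ether intact.

Step 10
Reactants: 17 alcohol
Product: 18 α-alkoxy aldehyde (C6 aldehyde; C5 O-(buta-2,3-dien-2-yl); C4 CH2OBn; C3 OBn vinyl carbinol)
Conditions: Dess–Martin periodinane, NaHCO3, CH2Cl2, 0 °C
Reagents that add atoms: none
Why: Buffered Dess–Martin oxidation gives the aldehyde without epimerisation at C5 or acid-induced loss of the allenyl ether; it is used directly.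

Step 11
Reactants: 19 (S)-4-benzyl-2-oxazolidinone; 20 methyl 4-chloro-4-oxobutanoate
Product: 22 (4S)-4-benzyl-3-(4-methoxy-4-oxobutanoyl)oxazolidin-2-one, via lithium oxazolidinide 21 (not isolated)
Conditions: n-BuLi, THF, −78 °C; 20, −78 → 0 °C
Reagents that add atoms: none
Why: N-acylation of the lithiated oxazolidinone with the acid chloride gives the succinate imide.

Step 12
Reactants: 22 succinate imide; 18 aldehyde
Product: 24 trans-γ-lactone imide (C12 lactone closed on O6; C7 bears the C8 imide; C6 bears the C5–C3 chain), via uncyclised syn-aldol adduct 23 (not isolated)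
Conditions: Bu2BOTf, iPr2NEt, CH2Cl2, 0 °C; 18, −78 → 23 °C; pH 7 buffer, MeOH
Reagents that add atoms: none
Why: Evans syn aldol: the Z-boron enolate at the imide α-carbon adds under control of the (S)-auxiliary, matched with the 3,4-anti (Cornforth/Felkin–Anh) preference of the α-alkoxy aldehyde, setting C7 and C6 (C5/C6 anti), and the aldolate then closes onto the methyl ester to give the trans-β,γ-disubstituted γ-lactone (tandem aldol–lactonisation).

Step 13
Reactants: 24 lactone imide
Product: 25 lactone carboxylic acid (C8 = CO2H)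
Conditions: LiOH, H2O2, THF/H2O, 0 °C; Na2SO3; NaH2PO4 (pH 5)
Reagents that add atoms: lithium hydroperoxide formed from LiOH and H2O2, [Li+].[O-]O
Why: Lithium hydroperoxide cleaves the exocyclic imide carbonyl selectively, releasing the C8 acid and the auxiliary while the lactone survives at 0 °C.

Step 14
Reactants: 25 lactone acid
Product: 26 α-(dimethylaminomethyl) lactone acid (C11 substituent trans to C8)
Conditions: LiN(SiMe3)2 (2.2 equiv), THF, −78 °C; Eschenmoser's salt, −78 → 0 °C
Reagents that add atoms: N,N-dimethylmethyleneiminium iodide, C=[N+](C)C.[I-]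
Why: The carboxylate–lactone enolate dianion undergoes a Mannich reaction with Eschenmoser's salt on the face trans to the C7 substituent, and the β-amino lactone is a classical masked α-methylene lactone, inert to enolates, palladium hydride and hydrogenation.

Step 15
Reactants: 26 amino acid; 27 mono-benzyl malonate
Product: 29 benzyl β-keto ester (C8 ketone, C9H2, CO2Bn), via acyl imidazolide 28 (not isolated)
Conditions: CDI, THF, rt; 27, MgCl2, Et3N, MeCN, rt → 40 °C; citric acid (pH 5)
Reagents that add atoms: none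
Why: Masamune C-acylation: the acyl imidazolide is attacked by the magnesium enolate of the malonate half-ester and decarboxylation gives the β-keto ester under near-neutral conditions that spare the allenyl ether and the Mannich base.

Step 16
Reactants: 29 β-keto ester allenyl ether
Product: 30 oxepanone (ring B closed; C10 bears C14H3 and a vinyl group; C9 carries CO2Bn as an epimer mixture)
Conditions: Pd2(dba)3·CHCl3 (2.5 mol %), trans-N,N′-bis[2-(diphenylphosphino)benzoyl]cyclohexane-1,2-diamine (7.5 mol %; the enantiomer that delivers the 10R product), PhCO2H (10 mol %), CH2Cl2 (0.005 M), rt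
Reagents that add atoms: none
Why: Proposed new method: zerovalent palladium and benzoic acid give a palladium hydride that adds to the terminal C=C of the allene (H to the central carbon C1), forming a 1-alkoxy-1-methyl-π-allyl complex whose oxygen-bearing terminus C10 has oxocarbenium character, and the enol of the β-keto ester (C9) attacks it anti to the metal, regenerating the catalyst. The closest known reaction types are the branch-selective palladium-catalysed addition of β-keto esters and related pronucleophiles to alkoxyallenes with this diamide bisphosphine ligand (intermolecular, monosubstituted allene) and intramolecular palladium-catalysed allylic alkylation of β-keto esters. Ring B closes 7-exo-trig onto the substituted allyl terminus, the 9-endo alternative at the CH2 terminus being disfavoured by ring size. The new quaternary stereocentre C10 is under catalyst control: the π-allyl faces interconvert by π–σ–π isomerisation through the primary terminus and the chiral pocket of the ligand selects the face on which C9 adds, to give C14 cis and the vinyl group trans to the C4 arm on ring B (10R in the target); the sense of induction is to be established by trial, while C9 forms as an inconsequential epimer mixture (removed in step 18). The step needs branched regioselectivity, C- over O-alkylation, facial selectivity at C10 and tolerance of lactone, amine and vinyl groups; these rest on the alkoxy substituent of the allyl unit, on the β-keto ester being the only pronucleophile of suitable acidity, on the ligand, and on the inertness of simple alkenes and benzyl ethers toward palladium hydride.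

Step 17
Reactants: 30 diene
Product: 32 saturated oxabicycle (ring A closed, C1–C2 single bond; C3 OBn, C15 OBn, C9 CO2Bn), via cycloheptene 31 (not isolated)
Conditions: camphorsulfonic acid (1.05 equiv), second-generation Hoveyda–Grubbs catalyst (10 mol %), toluene (0.002 M), 80 °C; then H2 (10 bar), 70 °C; NaHCO3
Reagents that add atoms: none
Why: Ring-closing metathesis joins the C3 vinyl carbinol and the C10 vinyl group as the cis C1=C2 alkene of ring A, a closure type with precedent for strained inside–outside bicyclo[4.4.1]undecenes, the trans bridge being fixed by the existing C5 and C10 centres; the ruthenium residue under H2 then saturates C1=C2 (tandem metathesis–hydrogenation) without touching the benzyl groups, and the acid keeps the amine protonated so that it does not bind ruthenium.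

Step 18
Reactants: 32 tribenzyl compound
Product: 34 keto diol (C8 ketone, C9H2, C3–OH, C15–OH), via β-keto acid 33 (not isolated)
Conditions: H2 (1 atm), Pd(OH)2/C, EtOH/AcOH, rt; filter; 50 °C
Reagents that add atoms: none
Why: Hydrogenolysis removes both benzyl ethers and the benzyl ester (acetic acid keeps the amine protonated so that it does not poison the catalyst), and the β-keto acid loses CO2 on gentle warming after filtration, so the activating group on C9 leaves without base and retro-oxa-Michael opening of the β-alkoxy ketone is avoided.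

Step 19
Reactants: 34 keto diol
Product: 35 C15 TBS ether
Conditions: TBSCl, imidazole, CH2Cl2, 0 °C
Reagents that add atoms: tert-butyldimethylsilyl chloride, CC(C)(C)[Si](C)(C)Cl
Why: The primary C15 hydroxyl is silylated selectively over the hindered secondary C3 hydroxyl.

Step 20
Reactants: 35 alcohol
Product: 36 C3 acetate
Conditions: Ac2O, pyridine, DMAP (cat.), CH2Cl2, 0 °C → rt
Reagents that add atoms: acetic anhydride, CC(=O)OC(C)=O
Why: Standard acylation of the remaining secondary hydroxyl installs the C3 acetate of the target.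

Step 21
Reactants: 36 ketone
Product: 37 C8 alcohol (hydroxyl cis to C11; H7/H8 cis)
Conditions: LiBH(s-Bu)3, THF, −78 °C; H2O
Reagents that add atoms: none
Why: The bulky borohydride should add to the C8 ketone from the face opposite the C7–C11 bond of the trans-fused lactone and the C14 methyl group, placing the hydroxyl cis to C11 as in the target, while acetate and lactone survive at −78 °C.

Step 22
Reactants: 38 (E)-crotonaldehyde
Product: 40 (Z)-2-bromobut-2-enal, via dibromoaldehyde 39 (not isolated)
Conditions: Br2, CH2Cl2, 0 °C; Et3N, 0 °C → rt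
Reagents that add atoms: bromine, BrBr
Why: Bromine adds across the C=C and triethylamine eliminates HBr through the enolisable α-position, giving the thermodynamically preferred (Z)-α-bromo enal with bromine cis to the methyl group.

Step 23
Reactants: 40 (Z)-2-bromobut-2-enal
Product: 41 (Z)-2-bromobut-2-en-1-ol
Conditions: NaBH4, CeCl3·7H2O, MeOH, 0 °C
Reagents that add atoms: none
Why: Luche reduction gives only 1,2-reduction of the enal, so the alkene geometry is kept.

Step 24
Reactants: 41 bromo alcohol
Product: 42 (Z)-(2-bromobut-2-enyloxy)(tert-butyl)dimethylsilane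
Conditions: TBSCl, imidazole, DMF, rt
Reagents that add atoms: tert-butyldimethylsilyl chloride, CC(C)(C)[Si](C)(C)Cl
Why: Standard silylation of the primary allylic alcohol.

Step 25
Reactants: 42 vinyl bromide
Product: 44 (Z)-2-[(tert-butyldimethylsilyloxy)methyl]but-2-enoic acid, via vinyllithium 43 (not isolated)
Conditions: t-BuLi (2.1 equiv), Et2O, −78 °C; CO2; pH 4
Reagents that add atoms: carbon dioxide, O=C=O
Why: Bromine–lithium exchange at −78 °C proceeds with retention of alkene geometry and carboxylation gives the protected acid with carboxyl cis to methyl (the sarracinic acid geometry).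

Step 26
Reactants: 37 C8 alcohol; 44 protected (Z)-acid
Product: 46 C8 ester (O-TBS sarracinate), via mixed anhydride 45 (not isolated)
Conditions: 44, 2,4,6-Cl3C6H2COCl, Et3N, toluene, rt; 37, toluene, 70 °C
Reagents that add atoms: none
Why: Yamaguchi esterification through the 2,4,6-trichlorobenzoyl mixed anhydride acylates the hindered C8 hydroxyl, and omitting DMAP avoids the conjugate addition–elimination that would isomerise the Z-alkene.

Step 27
Reactants: 46 amine
Product: 48 α-methylene lactone bis-TBS ether, via ammonium iodide 47 (not isolated)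
Conditions: MeI, MeOH, rt; NaHCO3, H2O/EtOAc, rt
Reagents that add atoms: none
Why: Exhaustive N-methylation makes the amine a leaving group and mild base effects Hofmann-type (E1cB) elimination to the α-methylene lactone, the standard unmasking of the amine adduct, without touching the other esters.

Step 28
Reactants: 48 bis-TBS ether
Product: 49 target CNP0195618.1
Conditions: HF·pyridine, pyridine, THF, 0 °C → rt
Reagents that add atoms: none
Why: Buffered HF·pyridine cleaves both primary TBS ethers under mildly acidic conditions that avoid acetyl migration and conjugate addition to the methylene lactone.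

**Compound list**
1 | (R)-3-hydroxy-γ-butyrolactone | O=C1C[C@@H](O)CO1 | starting material
2 | propargyl bromide | C#CCBr | starting material
3 | (4R)-4-(prop-2-yn-1-yloxy)oxolan-2-one | O=C1C[C@@H](OCC#C)CO1 | intermediate
4 | potassium (3R)-4-hydroxy-3-(prop-2-yn-1-yloxy)butanoate | [K+].[O-]C(=O)C[C@@H](OCC#C)CO | intermediate
5 | tert-butyldimethylsilyl (3R)-4-(tert-butyldimethylsilyloxy)-3-(prop-2-yn-1-yloxy)butanoate | CC(C)(C)[Si](C)(C)OC(=O)C[C@@H](OCC#C)CO[Si](C)(C)C(C)(C)C | intermediate
6 | (3R)-4-(tert-butyldimethylsilyloxy)-3-(prop-2-yn-1-yloxy)butanoic acid | OC(=O)C[C@@H](OCC#C)CO[Si](C)(C)C(C)(C)C | intermediate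
7 | (R)-4-benzyl-2-oxazolidinone | O=C1N[C@H](Cc2ccccc2)CO1 | starting material
8 | mixed pivalic anhydride of 6 | CC(C)(C)C(=O)OC(=O)C[C@@H](OCC#C)CO[Si](C)(C)C(C)(C)C | intermediate
9 | (4R)-4-benzyl-3-[(3R)-4-(tert-butyldimethylsilyloxy)-3-(prop-2-yn-1-yloxy)butanoyl]oxazolidin-2-one | O=C1OC[C@@H](Cc2ccccc2)N1C(=O)C[C@@H](OCC#C)CO[Si](C)(C)C(C)(C)C | intermediate
10 | acrolein | C=CC=O | starting material
11 | syn-aldol imide (C15 imide; C3 hydroxyl and vinyl; C5 O-propargyl; C6 OTBS) | O=C1OC[C@@H](Cc2ccccc2)N1C(=O)[C@@H]([C@@H](O)C=C)[C@@H](OCC#C)CO[Si](C)(C)C(C)(C)C | intermediate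
12 | (2S,3S)-2-[(1R)-2-(tert-butyldimethylsilyloxy)-1-(prop-2-yn-1-yloxy)ethyl]pent-4-ene-1,3-diol | OC[C@@H]([C@@H](O)C=C)[C@@H](OCC#C)CO[Si](C)(C)C(C)(C)C | intermediate
13 | O3,O15-dibenzyl ether of 12 | c1ccccc1COC[C@@H]([C@@H](OCc2ccccc2)C=C)[C@@H](OCC#C)CO[Si](C)(C)C(C)(C)C | intermediate
14 | O5-allenyl ether | c1ccccc1COC[C@@H]([C@@H](OCc2ccccc2)C=C)[C@@H](OC=C=C)CO[Si](C)(C)C(C)(C)C | intermediate
15 | 1-lithioallenyl ether | c1ccccc1COC[C@@H]([C@@H](OCc2ccccc2)C=C)[C@@H](OC([Li])=C=C)CO[Si](C)(C)C(C)(C)C | intermediate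
16 | O5-(buta-2,3-dien-2-yl) ether, C6 OTBS | c1ccccc1COC[C@@H]([C@@H](OCc2ccccc2)C=C)[C@@H](OC(C)=C=C)CO[Si](C)(C)C(C)(C)C | intermediate
17 | C6 primary alcohol | c1ccccc1COC[C@@H]([C@@H](OCc2ccccc2)C=C)[C@@H](OC(C)=C=C)CO | intermediate
18 | C6 aldehyde | c1ccccc1COC[C@@H]([C@@H](OCc2ccccc2)C=C)[C@@H](OC(C)=C=C)C=O | intermediate
19 | (S)-4-benzyl-2-oxazolidinone | O=C1N[C@@H](Cc2ccccc2)CO1 | starting material
20 | methyl 4-chloro-4-oxobutanoate | COC(=O)CCC(Cl)=O | starting material
21 | lithium salt of 19 | [Li]N1[C@@H](Cc2ccccc2)COC1=O | intermediate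
22 | (4S)-4-benzyl-3-(4-methoxy-4-oxobutanoyl)oxazolidin-2-one | COC(=O)CCC(=O)N1[C@@H](Cc2ccccc2)COC1=O | intermediate
23 | uncyclised syn-aldol adduct (C6 hydroxyl, C12 methyl ester, C8 imide) | COC(=O)C[C@H](C(=O)N1[C@@H](Cc2ccccc2)COC1=O)[C@H](O)[C@H](OC(C)=C=C)[C@@H](COCc3ccccc3)[C@@H](OCc4ccccc4)C=C | intermediate
24 | trans-γ-lactone imide | O=C1C[C@H](C(=O)N2[C@@H](Cc3ccccc3)COC2=O)[C@@H]([C@H](OC(C)=C=C)[C@@H](COCc4ccccc4)[C@@H](OCc5ccccc5)C=C)O1 | intermediate
25 | trans-γ-lactone C8 carboxylic acid | O=C1C[C@H](C(=O)O)[C@@H]([C@H](OC(C)=C=C)[C@@H](COCc2ccccc2)[C@@H](OCc3ccccc3)C=C)O1 | intermediate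
26 | α-(dimethylaminomethyl) lactone acid | O=C1[C@@H](CN(C)C)[C@H](C(=O)O)[C@@H]([C@H](OC(C)=C=C)[C@@H](COCc2ccccc2)[C@@H](OCc3ccccc3)C=C)O1 | intermediate
27 | mono-benzyl malonate | OC(=O)CC(=O)OCc1ccccc1 | starting material
28 | acyl imidazolide of 26 | O=C1[C@@H](CN(C)C)[C@H](C(=O)n2ccnc2)[C@@H]([C@H](OC(C)=C=C)[C@@H](COCc3ccccc3)[C@@H](OCc4ccccc4)C=C)O1 | intermediate
29 | benzyl β-keto ester (C8 ketone, C9H2) with O5-(1-methylallenyl) ether | O=C1[C@@H](CN(C)C)[C@H](C(=O)CC(=O)OCc2ccccc2)[C@@H]([C@H](OC(C)=C=C)[C@@H](COCc3ccccc3)[C@@H](OCc4ccccc4)C=C)O1 | intermediate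
30 | lactone-fused oxepanone (ring B; C10 methyl and vinyl; C9 CO2Bn) | O=C1[C@@H](CN(C)C)[C@@H]2C(=O)C(C(=O)OCc3ccccc3)[C@@](C)(C=C)O[C@H]([C@@H](COCc4ccccc4)[C@@H](OCc5ccccc5)C=C)[C@H]2O1 | intermediate
31 | oxabicyclic cycloheptene (C1=C2) | CN(C)C[C@@H]1C(=O)O[C@@H]2[C@@H]3O[C@](C)(C=C[C@H](OCc4ccccc4)[C@@H]3COCc5ccccc5)C(C(=O)OCc6ccccc6)C(=O)[C@@H]12 | intermediate
32 | saturated oxabicycle (C3 OBn, C15 OBn, C9 CO2Bn, C8 ketone) | CN(C)C[C@@H]1C(=O)O[C@@H]2[C@@H]3O[C@](C)(CC[C@H](OCc4ccccc4)[C@@H]3COCc5ccccc5)C(C(=O)OCc6ccccc6)C(=O)[C@@H]12 | intermediate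
33 | β-keto acid diol | CN(C)C[C@@H]1C(=O)O[C@@H]2[C@@H]3O[C@](C)(CC[C@H](O)[C@@H]3CO)C(C(=O)O)C(=O)[C@@H]12 | intermediate
34 | keto diol | CN(C)C[C@@H]1C(=O)O[C@@H]2[C@@H]3O[C@](C)(CC[C@H](O)[C@@H]3CO)CC(=O)[C@@H]12 | intermediate
35 | C15 TBS ether, C3 alcohol, C8 ketone | CN(C)C[C@@H]1C(=O)O[C@@H]2[C@@H]3O[C@](C)(CC[C@H](O)[C@@H]3CO[Si](C)(C)C(C)(C)C)CC(=O)[C@@H]12 | intermediate
36 | C3 acetate, C8 ketone | CN(C)C[C@@H]1C(=O)O[C@@H]2[C@@H]3O[C@](C)(CC[C@H](OC(C)=O)[C@@H]3CO[Si](C)(C)C(C)(C)C)CC(=O)[C@@H]12 | intermediate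
37 | C8 alcohol (as in target) | CN(C)C[C@@H]1C(=O)O[C@@H]2[C@@H]3O[C@](C)(CC[C@H](OC(C)=O)[C@@H]3CO[Si](C)(C)C(C)(C)C)C[C@@H](O)[C@@H]12 | intermediate
38 | (E)-crotonaldehyde | C/C=C/C=O | starting material
39 | 2,3-dibromobutanal | CC(Br)C(Br)C=O | intermediate
40 | (Z)-2-bromobut-2-enal | C/C=C(\Br)C=O | intermediate
41 | (Z)-2-bromobut-2-en-1-ol | C/C=C(\Br)CO | intermediate
42 | (Z)-(2-bromobut-2-enyloxy)(tert-butyl)dimethylsilane | C/C=C(\Br)CO[Si](C)(C)C(C)(C)C | intermediate
43 | (Z)-vinyllithium from 42 | C/C=C(\[Li])CO[Si](C)(C)C(C)(C)C | intermediate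
44 | (Z)-2-[(tert-butyldimethylsilyloxy)methyl]but-2-enoic acid | C/C=C(\C(=O)O)CO[Si](C)(C)C(C)(C)C | intermediate
45 | mixed anhydride of 44 with 2,4,6-trichlorobenzoic acid | C/C=C(\C(=O)OC(=O)c1c(Cl)cc(Cl)cc1Cl)CO[Si](C)(C)C(C)(C)C | intermediate
46 | C8 O-TBS-sarracinate, amine adduct | CN(C)C[C@@H]1C(=O)O[C@@H]2[C@@H]3O[C@](C)(CC[C@H](OC(C)=O)[C@@H]3CO[Si](C)(C)C(C)(C)C)C[C@@H](OC(=O)/C(=C\C)CO[Si](C)(C)C(C)(C)C)[C@@H]12 | intermediate
47 | trimethylammonium iodide of 46 | C[N+](C)(C)C[C@@H]1C(=O)O[C@@H]2[C@@H]3O[C@](C)(CC[C@H](OC(C)=O)[C@@H]3CO[Si](C)(C)C(C)(C)C)C[C@@H](OC(=O)/C(=C\C)CO[Si](C)(C)C(C)(C)C)[C@@H]12.[I-] | intermediate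
48 | bis-TBS ether of the target | C=C1C(=O)O[C@@H]2[C@@H]3O[C@](C)(CC[C@H](OC(C)=O)[C@@H]3CO[Si](C)(C)C(C)(C)C)C[C@@H](OC(=O)/C(=C\C)CO[Si](C)(C)C(C)(C)C)[C@@H]12 | intermediate
49 | CNP0195618.1 | C=C1C(=O)O[C@@H]2[C@@H]3O[C@](C)(CC[C@H](OC(C)=O)[C@@H]3CO)C[C@@H](OC(=O)/C(=C\C)CO)[C@@H]12 | target

**Count and risks**
Total steps: 28. Longest linear sequence: 23 steps (1–10, 12–21, 26–28).

1. Step 16 (Proposed new method). The cyclisation may stall, oligomerise, isomerise the allene to a 2-alkoxydiene, or show poor catalyst control of the face at C10. Fallback (known oxocarbenium chemistry instead of a π-allyl): from 29, PPTS-catalysed addition of methanol to the allenyl ether should give the mixed methyl vinyl ketal F1. TMSOTf/2,6-lutidine then forms the silyl enol ether of the β-keto ester in situ and further TMSOTf at −78 °C ionises the ketal, so that an intramolecular Mukaiyama-type addition to the vinyl oxocarbenium closes ring B. After separation of the C10 epimers this returns to 30.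

2. Step 17. Ring A must close across the trans (inside–outside) relationship of C5 and C10; strain may divert metathesis to oligomers, or the ruthenium hydride may isomerise the allylic ethers. Fallback (carbonyl coupling instead of metathesis): from 30, OsO4/NaIO4 with 2,6-lutidine cleaves both vinyl groups to the dialdehyde F2. SmI2-mediated pinacol cyclisation at high dilution gives the C1,C2-diol F3, thiocarbonyldiimidazole converts it into the cyclic thiocarbonate F4, and Corey–Winter elimination (P(OMe)3, heat) gives cycloheptene 31. Hydrogenation with RhCl(PPh3)3 then returns to 32.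

3. Step 21. Hydride delivery to the C8 ketone may show poor facial selectivity, or the borohydride may partly remove the acetate. Fallback (inversion instead of direct reduction): from 36, reduction with NaBH4/CeCl3·7H2O at −78 °C and separation gives the 8-epi alcohol F5. Mitsunobu esterification with acid 44 (PPh3, DIAD) inverts C8 and returns to 46.

**Further compounds**
F1 | step 16 | mixed methyl vinyl ketal of 29 (O5–C(CH3)(OCH3)–CH=CH2) | O=C1[C@@H](CN(C)C)[C@H](C(=O)CC(=O)OCc2ccccc2)[C@@H]([C@H](OC(C)(OC)C=C)[C@@H](COCc3ccccc3)[C@@H](OCc4ccccc4)C=C)O1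
F2 | step 17 | C1,C2-dialdehyde from 30 | O=C1[C@@H](CN(C)C)[C@@H]2C(=O)C(C(=O)OCc3ccccc3)[C@@](C)(C=O)O[C@H]([C@@H](COCc4ccccc4)[C@@H](OCc5ccccc5)C=O)[C@H]2O1
F3 | step 17 | bicyclic C1,C2-diol | CN(C)C[C@@H]1C(=O)O[C@@H]2[C@@H]3O[C@](C)(C(O)C(O)[C@H](OCc4ccccc4)[C@@H]3COCc5ccccc5)C(C(=O)OCc6ccccc6)C(=O)[C@@H]12
F4 | step 17 | cyclic C1,C2-thiocarbonate | CN(C)C[C@@H]1C(=O)O[C@@H]2[C@@H]3O[C@](C)(C4OC(=S)OC4[C@H](OCc5ccccc5)[C@@H]3COCc6ccccc6)C(C(=O)OCc7ccccc7)C(=O)[C@@H]12
F5 | step 21 | 8-epi alcohol of 37 | CN(C)C[C@@H]1C(=O)O[C@@H]2[C@@H]3O[C@](C)(CC[C@H](OC(C)=O)[C@@H]3CO[Si](C)(C)C(C)(C)C)C[C@H](O)[C@@H]12
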